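**Plan**

1. Retrosynthesis (locants: unprimed and primed = flavone, double-primed = flavanone, triple-primed = its 4-hydroxyphenyl ring): the O-benzyl groups at C5 and C4''' are cut first, then ring A'' at C8''–C8a'' and C4a''–C5''. The diene is then cut at its two O–Si bonds, the acetyl–Cα bond and the flavone C3–CH2 bond, and the pyranone at C5–Br and at O1–C6/C2–C3.
2. Enabling feature: ring A'' (C4a'', C5'', C6'', C7'', C8'', C8a'') is a phloroglucinol ring held between flavone C3 (on C6'') and the stereogenic pyranone ring C'' (O1'', C2'', C3'', C4'', fused at C4a''–C8a''). C5''–C8'' with their two oxygens and the flavone map onto a flavonyl-substituted 1,1,3-trioxygenated diene, and C4a''/C8a'' with O1'' map onto C5/C6 of a 5-bromo-2,3-dihydropyran-4-one, so the halves are joined by building this ring and no biaryl coupling is needed.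
3. Forward: flavone rings A, C and B come intact from apigenin and the diene arm is grown on C3 (steps 1–7). Ring C'' is made by a catalytic asymmetric hetero-Diels–Alder reaction and brominated (steps 8–9), ring A'' is closed last (step 10), and hydrogenolysis frees the phenols (step 11).
4. Stereochemistry: C2'' (R), the only stereocentre, is set in step 8 by the (R)-BINOL–Ti(OiPr)4 catalyst; none of its four bonds is made or broken afterwards.

Key step: step 10

Assumption: the (R)-BINOL–Ti(OiPr)4 catalyst is taken to direct the diene to the Re face of the aromatic aldehyde, which gives the (2R) pyranone; the sense is to be checked on the product of step 8, and (S)-BINOL would be used instead if it proves opposite.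

Abbreviation in names: Fl = 5-(benzyloxy)-7-methoxy-2-(4-methoxyphenyl)-4-oxo-4H-chromen-3-yl.

**Route**

Step 1
Reactants: 1 apigenin [5,7-dihydroxy-2-(4-hydroxyphenyl)-4H-chromen-4-one]
Product: 2 5-hydroxy-7-methoxy-2-(4-methoxyphenyl)-4H-chromen-4-one
Conditions: MeI (2.3 equiv), K2CO3, DMF, 20 °C
Reagents that add atoms: iodomethane, CI
Why: Williamson etherification should take the acidic, unchelated 7- and 4'-hydroxyls, while the 5-hydroxyl, hydrogen-bonded to the C4 carbonyl, stays free under these mild conditions.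

Step 2
Reactants: 2 5-hydroxy-7-methoxy-2-(4-methoxyphenyl)-4H-chromen-4-one
Product: 3 5-(benzyloxy)-7-methoxy-2-(4-methoxyphenyl)-4H-chromen-4-one
Conditions: BnBr (1.5 equiv), K2CO3, DMF, 80 °C
Reagents that add atoms: benzyl bromide, BrCc1ccccc1
Why: Williamson benzylation under forcing conditions should cap the chelated 5-hydroxyl, which removes the only acidic proton before the strong-base steps and leaves a group that the final hydrogenolysis takes off.

Step 3
Reactants: 3 5-(benzyloxy)-7-methoxy-2-(4-methoxyphenyl)-4H-chromen-4-one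
Product: 5 5-(benzyloxy)-3-iodo-7-methoxy-2-(4-methoxyphenyl)-4H-chromen-4-one, via 3-lithioflavone 4 (not isolated)
Conditions: LiN(iPr)2 (1.3 equiv), THF, −78 °C; I2, −78 → 0 °C
Reagents that add atoms: iodine, II
Why: Directed lithiation and iodine quench should be regiospecific because C3–H is the most acidic C–H of a flavone, whereas electrophilic iodination would attack C6/C8 of the electron-rich ring A.

Step 4
Reactants: 5 5-(benzyloxy)-3-iodo-7-methoxy-2-(4-methoxyphenyl)-4H-chromen-4-one
Product: 6 methyl 2-Fl-acetate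
Conditions: BrZnCH2CO2Me (2 equiv; preformed from BrCH2CO2Me and Zn dust in THF at 40 °C), Pd2(dba)3 (2.5 mol %), XPhos (10 mol %), THF, 60 °C
Reagents that add atoms: methyl bromoacetate, COC(=O)CBr
Why: Negishi-type cross-coupling of the Reformatsky reagent BrZnCH2CO2Me with the vinylic C3–I bond (oxidative addition to zerovalent palladium, transmetalation, reductive elimination) should install the acetate arm under neutral conditions that spare the pyrone.

Step 5
Reactants: 6 methyl 2-Fl-acetate
Product: 8 methyl 2-Fl-3-oxobutanoate (racemic and largely enolised), via lithium ester enolate 7 (not isolated)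
Conditions: LiN(SiMe3)2 (2.2 equiv), THF, −78 °C; AcCl (1.1 equiv), −78 → 0 °C; aq. NH4Cl
Reagents that add atoms: acetyl chloride, CC(=O)Cl
Why: Crossed Claisen C-acylation of the lithium ester enolate by an acid chloride should give the β-keto ester, the second equivalent of base taking up the more acidic product as it forms.

Step 6
Reactants: 8 methyl 2-Fl-3-oxobutanoate
Product: 9 methyl 2-Fl-3-(trimethylsilyloxy)but-2-enoate (E/Z mixture)
Conditions: Me3SiCl (1.5 equiv), Et3N (1.6 equiv), toluene, 20 °C
Reagents that add atoms: chlorotrimethylsilane, C[Si](C)(C)Cl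
Why: O-silylation of the enolised β-keto ester by soft enolisation is the standard first stage in making 1,3-bis(silyloxy)dienes and should proceed likewise with the C2 aryl substituent.

Step 7
Reactants: 9 methyl 2-Fl-3-(trimethylsilyloxy)but-2-enoate
Product: 11 2-Fl-1-methoxy-1,3-bis(trimethylsilyloxy)buta-1,3-diene (either ketene acetal geometry), via lithium dienolate 10 (not isolated)
Conditions: LiN(iPr)2 (1.3 equiv), THF, −78 °C; Me3SiCl (1.5 equiv), −78 → 20 °C; evaporation, filtration in dry toluene under Ar, used crude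
Reagents that add atoms: chlorotrimethylsilane, C[Si](C)(C)Cl
Why: Kinetic γ-deprotonation of the vinylogous methyl group and O-silylation of the extended ester enolate is the standard second stage for 1-alkoxy-1,3-bis(silyloxy)buta-1,3-dienes, including 2-substituted ones, and either ketene acetal geometry serves in step 10.

Step 8
Reactants: 12 4-(benzyloxy)benzaldehyde; 13 (E)-1-methoxy-3-(trimethylsilyloxy)buta-1,3-diene
Product: 15 (2R)-2-[4-(benzyloxy)phenyl]-2,3-dihydro-4H-pyran-4-one, via silylated aldol adduct 14 (not isolated)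
Conditions: (R)-BINOL (20 mol %), Ti(OiPr)4 (10 mol %), 4 Å MS, Et2O, −20 °C; then CF3CO2H, CH2Cl2, 0 °C
Reagents that add atoms: none
Why: Catalytic asymmetric hetero-Diels–Alder reaction in its Mukaiyama aldol and acid cyclisation form, in which the chiral (R)-BINOL–Ti(OiPr)4 complex shields one aldehyde face and so sets C2 (R) before acid closes the ring and expels methanol.

Step 9
Reactants: 15 (2R)-2-[4-(benzyloxy)phenyl]-2,3-dihydro-4H-pyran-4-one
Product: 16 (2R)-2-[4-(benzyloxy)phenyl]-5-bromo-2,3-dihydro-4H-pyran-4-one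
Conditions: NBS (1.05 equiv), CH2Cl2, 0 °C, dark
Reagents that add atoms: N-bromosuccinimide, O=C1CCC(=O)N1Br
Why: Electrophilic α-bromination of a cyclic vinylogous ester should occur at the nucleophilic enol ether carbon C5, the oxocarbenium ion then losing the C5 proton to restore the enone, with C2 untouched.

Step 10
Reactants: 16 (2R)-2-[4-(benzyloxy)phenyl]-5-bromo-2,3-dihydro-4H-pyran-4-one; 11 2-Fl-1-methoxy-1,3-bis(trimethylsilyloxy)buta-1,3-diene
Product: 19 5-(benzyloxy)-3-[(2R)-2-[4-(benzyloxy)phenyl]-5,7-dihydroxy-4-oxo-3,4-dihydro-2H-chromen-6-yl]-7-methoxy-2-(4-methoxyphenyl)-4H-chromen-4-one (5,4'''-di-O-benzyl ether of the target), via Michael adduct 17 (not isolated), via bromo diketone 18 (not isolated)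
Conditions: Me3SiOTf (0.3 equiv), CH2Cl2, −78 → −20 °C; then Et3N (3 equiv), −20 → 20 °C; 1 M HCl, THF, 0 °C
Reagents that add atoms: none
Why: Proposed new method: Me3SiOTf silylates the C4 carbonyl of 16 to a cyclic oxocarbenium ion, the CH2 terminus of 11 attacks its C6 (future C8a'') in a vinylogous Mukaiyama–Michael step to give 17, the bromine-bearing silyl enol ether carbon C5 (future C4a'') then attacks the silyl-activated ester carbon (future C5''), methoxytrimethylsilane is lost to give 18, and Et3N removes HBr across C4a''–C8a'' so that enolisation aromatises the ring. The closest known reactions are the cycloaddition and aromatisation of 1,1,3-trioxygenated silyloxydienes with halogenated quinones and bromo enones, the Me3SiOTf-mediated domino additions of 1,3-bis(silyloxy)dienes to chromones, and Lewis acid Mukaiyama–Michael additions to 2,3-dihydropyran-4-ones; new here are the 5-bromo-dihydropyranone as two-carbon partner and a diene carrying a heteroaryl group on C2. Ring A'' closes as a stepwise formal [4+2] process, the intermolecular C8''–C8a'' bond being followed by a 6-(enolexo)-exo-trig closure of C4a''–C5''. No stereocentre that survives is created, since the centres at C4a'' and C8a'' in 17 and 18 vanish on aromatisation and C2'' is a spectator. The step needs regiocontrol, which polarity matching supplies (the nucleophilic diene CH2 pairs with the electrophilic β-carbon C6, so the flavone ends on C6'' between the two new hydroxyls), and the right oxidation level, which the bromine supplies, because its loss as HBr lets the ring aromatise with O1'' still on C8a''. The competing [3+3] closure of diene C2 onto C4=O is disfavoured because that carbon bears the flavone and could not aromatise, and low temperature with only brief exposure to a weak base should protect C2'' from retro-oxa-Michael opening.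

Step 11
Reactants: 19 5,4'''-di-O-benzyl ether of the target
Product: 20 5-hydroxy-3-[(2R)-5,7-dihydroxy-2-(4-hydroxyphenyl)-4-oxo-3,4-dihydro-2H-chromen-6-yl]-7-methoxy-2-(4-methoxyphenyl)-4H-chromen-4-one (CNP0292254.1)
Conditions: H2 (1 atm), 10% Pd/C, EtOAc–MeOH, 20 °C
Reagents that add atoms: none
Why: Hydrogenolysis of the two aryl benzyl ethers under neutral conditions should leave the tetrasubstituted flavone C2=C3 bond, both ketones and the ring C2''–O bond intact, and the neutral medium avoids chalcone-type racemisation of the flavanone.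

**Compound list**

1 | apigenin, 5,7-dihydroxy-2-(4-hydroxyphenyl)-4H-chromen-4-one | O=c1cc(-c2ccc(O)cc2)oc2cc(O)cc(O)c12 | starting material
2 | 5-hydroxy-7-methoxy-2-(4-methoxyphenyl)-4H-chromen-4-one | COc1ccc(-c2cc(=O)c3c(O)cc(OC)cc3o2)cc1 | intermediate
3 | 5-(benzyloxy)-7-methoxy-2-(4-methoxyphenyl)-4H-chromen-4-one | COc1ccc(-c2cc(=O)c3c(OCc4ccccc4)cc(OC)cc3o2)cc1 | intermediate
4 | 5-(benzyloxy)-3-lithio-7-methoxy-2-(4-methoxyphenyl)-4H-chromen-4-one | COc1ccc(-c2oc3cc(OC)cc(OCc4ccccc4)c3c(=O)c2[Li])cc1 | intermediate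
5 | 5-(benzyloxy)-3-iodo-7-methoxy-2-(4-methoxyphenyl)-4H-chromen-4-one | COc1ccc(-c2oc3cc(OC)cc(OCc4ccccc4)c3c(=O)c2I)cc1 | intermediate
6 | methyl 2-[5-(benzyloxy)-7-methoxy-2-(4-methoxyphenyl)-4-oxo-4H-chromen-3-yl]acetate | COC(=O)Cc1c(-c2ccc(OC)cc2)oc2cc(OC)cc(OCc3ccccc3)c2c1=O | intermediate
7 | lithium enolate of 6 | [Li+].COC([O-])=Cc1c(-c2ccc(OC)cc2)oc2cc(OC)cc(OCc3ccccc3)c2c1=O | intermediate
8 | methyl 2-[5-(benzyloxy)-7-methoxy-2-(4-methoxyphenyl)-4-oxo-4H-chromen-3-yl]-3-oxobutanoate (racemic) | COC(=O)C(C(C)=O)c1c(-c2ccc(OC)cc2)oc2cc(OC)cc(OCc3ccccc3)c2c1=O | intermediate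
9 | methyl 2-[5-(benzyloxy)-7-methoxy-2-(4-methoxyphenyl)-4-oxo-4H-chromen-3-yl]-3-(trimethylsilyloxy)but-2-enoate (E/Z mixture) | COC(=O)C(=C(C)O[Si](C)(C)C)c1c(-c2ccc(OC)cc2)oc2cc(OC)cc(OCc3ccccc3)c2c1=O | intermediate
10 | lithium dienolate of 9 (γ-deprotonated) | [Li+].C=C(O[Si](C)(C)C)C(=C(OC)[O-])c1c(-c2ccc(OC)cc2)oc2cc(OC)cc(OCc3ccccc3)c2c1=O | intermediate
11 | 5-(benzyloxy)-7-methoxy-3-[1-methoxy-1,3-bis(trimethylsilyloxy)buta-1,3-dien-2-yl]-2-(4-methoxyphenyl)-4H-chromen-4-one (either ketene acetal geometry) | C=C(O[Si](C)(C)C)C(=C(OC)O[Si](C)(C)C)c1c(-c2ccc(OC)cc2)oc2cc(OC)cc(OCc3ccccc3)c2c1=O | intermediate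
12 | 4-(benzyloxy)benzaldehyde | O=Cc1ccc(OCc2ccccc2)cc1 | starting material
13 | (E)-1-methoxy-3-(trimethylsilyloxy)buta-1,3-diene | CO/C=C/C(=C)O[Si](C)(C)C | starting material
14 | (1E,5R)-5-[4-(benzyloxy)phenyl]-1-methoxy-5-(trimethylsilyloxy)pent-1-en-3-one | CO/C=C/C(=O)C[C@H](c1ccc(OCc2ccccc2)cc1)O[Si](C)(C)C | intermediate
15 | (2R)-2-[4-(benzyloxy)phenyl]-2,3-dihydro-4H-pyran-4-one | O=C1C[C@H](c2ccc(OCc3ccccc3)cc2)OC=C1 | intermediate
16 | (2R)-2-[4-(benzyloxy)phenyl]-5-bromo-2,3-dihydro-4H-pyran-4-one | O=C1C[C@H](c2ccc(OCc3ccccc3)cc2)OC=C1Br | intermediate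
17 | methyl 4-[(2R)-2-[4-(benzyloxy)phenyl]-5-bromo-4-(trimethylsilyloxy)-3,6-dihydro-2H-pyran-6-yl]-2-Fl-3-(trimethylsilyloxy)but-2-enoate (C6 of the pyran ring unassigned, trans to the aryl group expected) | COC(=O)C(=C(CC1O[C@@H](c2ccc(OCc3ccccc3)cc2)CC(O[Si](C)(C)C)=C1Br)O[Si](C)(C)C)c1c(-c2ccc(OC)cc2)oc2cc(OC)cc(OCc3ccccc3)c2c1=O | intermediate
18 | (2R)-2-[4-(benzyloxy)phenyl]-4a-bromo-6-Fl-7-(trimethylsilyloxy)-2,3,8,8a-tetrahydro-4H-chromene-4,5(4aH)-dione (C4a and C8a unassigned) | O=C1C[C@H](c2ccc(OCc3ccccc3)cc2)OC2CC(O[Si](C)(C)C)=C(c3c(-c4ccc(OC)cc4)oc4cc(OC)cc(OCc5ccccc5)c4c3=O)C(=O)C12Br | intermediate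
19 | 5-(benzyloxy)-3-[(2R)-2-[4-(benzyloxy)phenyl]-5,7-dihydroxy-4-oxo-3,4-dihydro-2H-chromen-6-yl]-7-methoxy-2-(4-methoxyphenyl)-4H-chromen-4-one | COc1ccc(-c2oc3cc(OC)cc(OCc4ccccc4)c3c(=O)c2-c2c(O)cc3c(c2O)C(=O)C[C@H](c2ccc(OCc4ccccc4)cc2)O3)cc1 | intermediate
20 | 5-hydroxy-3-[(2R)-5,7-dihydroxy-2-(4-hydroxyphenyl)-4-oxo-3,4-dihydro-2H-chromen-6-yl]-7-methoxy-2-(4-methoxyphenyl)-4H-chromen-4-one | COc1ccc(-c2oc3cc(OC)cc(O)c3c(=O)c2-c2c(O)cc3c(c2O)C(=O)C[C@H](c2ccc(O)cc2)O3)cc1 | target

**Step count**

Total step count: 11. Longest linear sequence: 9 steps (steps 1–7, 10 and 11, from apigenin); the pyranone branch adds 2 steps (8 and 9) before the union.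

**Steps most likely to fail**

Step 10 (the step that carries the label of a proposed new method). The cascade may stall after the Mukaiyama–Michael addition, because the bromine-bearing silyl enol ether is a weak nucleophile toward the ester. O1'' may leave by β-elimination before bromide is lost, or bromine may be lost reductively, either of which gives an open-chain resorcinol. The Lewis acid may also ionise the benzylic C2''–O bond and erode enantiomeric purity. Loss of the 5-O-benzyl group would be harmless, as step 11 removes it anyway.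

The fallback uses known reactions only, brings ring A'' in preformed and sets C2'' afterwards; it sets out from iodide 5 and returns at target 20. Commercial 5,7-dihydroxychromone would be benzylated at the unchelated hydroxyl (BnBr, K2CO3, acetone) to 7-(benzyloxy)-5-hydroxy-4H-chromen-4-one F1. Iodination ortho to the chelated phenol (benzyltrimethylammonium dichloroiodate, CaCO3, CH2Cl2–MeOH) would give 7-(benzyloxy)-5-hydroxy-6-iodo-4H-chromen-4-one F2. Benzylation (BnBr, K2CO3, DMF) would give 5,7-bis(benzyloxy)-6-iodo-4H-chromen-4-one F3, and Miyaura borylation (B2pin2, PdCl2(dppf), KOAc, dioxane) the 6-pinacolboronate F4. Suzuki–Miyaura coupling of F4 with 5 (Pd(OAc)2, SPhos, K3PO4, toluene–water) would give 5,7-bis(benzyloxy)-6-Fl-4H-chromen-4-one F5. Asymmetric conjugate addition of 4-(benzyloxy)phenylboronic acid to the unsubstituted chromone C2=C3 bond (Pd(OCOCF3)2, the t-BuPyOX enantiomer that gives 2R) would give the 5,5'',7'',4'''-tetra-O-benzyl ether of the target F6; the 2-aryl flavone is inert here. Hydrogenolysis as in step 11 then gives 20.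

Step 7. Silylation of the hindered dienolate may be incomplete or occur on carbon, and the ketene acetal may hydrolyse during isolation, so that the diene reaches step 10 degraded. The fallback sets out from 9 and returns at 19 without a new compound. Lithium dienolate 10 would be generated as in step 7 and, in place of silylation, treated directly with bromopyranone 16 (THF, −78 → 0 °C) in an anionic Michael–Dieckmann annulation of the Staunton–Weinreb type. This comprises conjugate addition of the CH2 terminus to C6, Dieckmann closure of the bromo enolate on the methyl ester, loss of HBr to the released methoxide and enolisation; acidic work-up removes the remaining silyl group.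

Step 4. Oxidative addition and transmetalation at C3, flanked by the aryl group and the carbonyl, may be slow, so that protodeiodination back to 3 or self-condensation of BrZnCH2CO2Me takes over. The fallback sets out from 5 and returns at 6. Stille coupling with allyltributylstannane (Pd(PPh3)4, LiCl, DMF, 90 °C) would give 3-allyl-5-(benzyloxy)-7-methoxy-2-(4-methoxyphenyl)-4H-chromen-4-one F7. Ozonolysis of the terminal alkene in CH2Cl2 and methanolic NaOH at −78 °C (indicator-controlled) would convert it directly into methyl ester 6.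

**Further compounds**

F1 | step 10 | 7-(benzyloxy)-5-hydroxy-4H-chromen-4-one | O=c1ccoc2cc(OCc3ccccc3)cc(O)c12
F2 | step 10 | 7-(benzyloxy)-5-hydroxy-6-iodo-4H-chromen-4-one | O=c1ccoc2cc(OCc3ccccc3)c(I)c(O)c12
F3 | step 10 | 5,7-bis(benzyloxy)-6-iodo-4H-chromen-4-one | O=c1ccoc2cc(OCc3ccccc3)c(I)c(OCc3ccccc3)c12
F4 | step 10 | 5,7-bis(benzyloxy)-6-(4,4,5,5-tetramethyl-1,3,2-dioxaborolan-2-yl)-4H-chromen-4-one | O=c1ccoc2cc(OCc3ccccc3)c(B3OC(C)(C)C(C)(C)O3)c(OCc3ccccc3)c12
F5 | step 10 | 5-(benzyloxy)-3-[5,7-bis(benzyloxy)-4-oxo-4H-chromen-6-yl]-7-methoxy-2-(4-methoxyphenyl)-4H-chromen-4-one | COc1ccc(-c2oc3cc(OC)cc(OCc4ccccc4)c3c(=O)c2-c2c(OCc3ccccc3)cc3occc(=O)c3c2OCc2ccccc2)cc1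
F6 | step 10 | 5-(benzyloxy)-3-[(2R)-5,7-bis(benzyloxy)-2-[4-(benzyloxy)phenyl]-4-oxo-3,4-dihydro-2H-chromen-6-yl]-7-methoxy-2-(4-methoxyphenyl)-4H-chromen-4-one | COc1ccc(-c2oc3cc(OC)cc(OCc4ccccc4)c3c(=O)c2-c2c(OCc3ccccc3)cc3c(c2OCc2ccccc2)C(=O)C[C@H](c2ccc(OCc4ccccc4)cc2)O3)cc1
F0 | step 7 | none | none
F7 | step 4 | 3-allyl-5-(benzyloxy)-7-methoxy-2-(4-methoxyphenyl)-4H-chromen-4-one | C=CCc1c(-c2ccc(OC)cc2)oc2cc(OC)cc(OCc3ccccc3)c2c1=O
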